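A bookkeeper's two columns will do for this flask: what stands of the substrate at 20 h, and where the rest has gone.

| flask | substrate | reagent in the second phase | remark | time | volume of the second phase over the first |
|---|---|---|---|---|---|
| south | 0.18 M | 0.76 M | run made earlier |  |  |
| west | 0.18 M | 1.2 M | run made earlier |  |  |
| north-west | 0.27 M | 0.54 M | run made earlier |  |  |
| flask | 0.18 M | 0.540 M |  | 20 h | 1.0 |

- south (time / h: target / %, substrate / %): 1.50: 0.6, 100.2; 3.00: 0.8, 98.3; 6.00: 2.2, 96.5; 10.0: 7.4, 90.5; 20.0: 16.0, 74.1
- west (time / h: target / %, substrate / %): 1.50: 0, 99.5; 3.00: 1.0, 98.6; 6.00: 4.4, 94.7; 10.0: 10.3, 86.1; 20.0: 22.9, 61.3
- north-west (time / h: target / %, substrate / %): 2.00: 0.7, 99.4; 5.00: 2.2, 97.4; 10.0: 4.5, 93.6; 15.0: 6.4, 87.6; 20.0: 9.8, 81.9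

(each reading ± 0.5 percentage points)

- percentages count the substrate that a species holds: one side product counts as two
- target is meant together with its product in the second phase
- in the second phase: reagent in the second phase, product in the second phase; everything else is in the first
- charges count per volume of the first phase; a concentration in a rate is the amount of a species over the volume of its own phase; every rate counts per litre of the first phase
- steps thought possible: substrate + reagent in the reaction phase -> target; substrate + target -> side product; target -> decomposed product; reagent in the reaction phase <-> reagent in the second phase; target <-> product in the second phase
- the earlier runs hold the two phases in the same ratio of volumes as the flask asked about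

1. the target and product in the second phase together standing at 20 h, as a percentage of the substrate charged
2. part of the substrate charged that has reacted at 20 h

At 0.18 M against 0.540 M of reagent in the second phase, the substrate is the limiting reagent, so its moles are the ones we book. We carry one quantity, the turnover count: the natural log of charged over left at 20.0 h, per molar of reagent charged. We read it from the two runs at the flask's substrate charge:

south, 74.1% left: 0.394 /M
west, 61.3% left: 0.408 /M
their mean, the turnover count: 0.401 /M

The west run had 1.58 times the reagent of the south run, yet the two readings lie close. So, with time, substrate charge and volume ratio held, we take the log loss as proportional to the reagent charged. The north-west run, at 0.27 M of substrate, reads 0.370 /M; its substrate charge differs, so it stays out of the mean.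

For the second entry we need the substrate lost but not found as target, per unit of target. This reads 0.619 in south and 0.690 in west, mean 0.654. Our ledger for the flask, in percent of the substrate charged:

substrate left: 80.5%
reacted: 19.5%
target with its product in the second phase: 11.8%
decomposed product and side product: 7.70%

The forecast gives 18.9% reacted and 11.4% target. Like us, it holds that the log loss “scales about first order in reagent”, but both its numbers stand below ours, by 0.60 percentage points and 0.40 points.

The flask gives 11.4% of target and 19.5% reacted.

    substrate + reagent in the reaction phase → target (k = 0.340 /M/h)
    substrate + target → side product (k = 0.120 /M/h)
    target → decomposed product (k = 0.0610 /h)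
    reagent in the reaction phase ⇌ reagent in the second phase, rate k4*([reagent in the reaction phase] - [reagent in the second phase]/K4) per volume of the first phase (partition coefficient = 1.90, kL = 0.0170 /h)
    target ⇌ product in the second phase, rate k5*([target] - [product in the second phase]/K5) per volume of the first phase (partition coefficient = 2.60, kL = 0.0390 /h)

In this flask the half-life of reaction-phase target by decomposition alone, 11 h, is shorter than the 32 h by the side step alone, the other concentrations as charged. The count of 0.401 /M now goes to a neighbour of this flask, read at the same 20 h with 0.696 M of reagent in the second phase. The count reckons 24.4% reacted for that neighbour, 4.9 points above this flask, and the simulated neighbour stands 5 points above this flask.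

Readings and results come from a simulation with constants of no real substance; noise was put on by code.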